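We start from a leftover: at 80.0 min in the winter run, [substrate] reads 0% and [target] 80.0%, so 20.0% of the charge stands unread. Call this L, the charge minus [substrate] and [target].

| flask | substrate | temperature | remark | time |
|---|---|---|---|---|
| summer | 0.14 M | −8 °C | run made earlier |  |
| winter | 0.22 M | 20 °C | run made earlier |  |
| violet | 0.10 M | 5 °C |  | 4.0 h |
| blue | 0.10 M | −20 °C |  | 4.0 h |
| green | 0.10 M | 30 °C |  | 4.0 h |

summer run (percent of the substrate charged)

| time / h | target / % | substrate / % |
|---|---|---|
| 0.500 | 8.6 | 82.5 |
| 0.833 | 14.5 | 73.0 |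
| 1.33 | 20.7 | 58.9 |
| 1.50 | 22.7 | 56.6 |
| 2.50 | 34.0 | 38.0 |
| 4.00 | 44.9 | 21.2 |
| 6.00 | 54.2 | 10.5 |

winter run (percent of the substrate charged)

| time / min | target / % | substrate / % |
|---|---|---|
| 8.00 | 43.7 | 12.8 |
| 12.0 | 49.1 | 4.3 |
| 20.0 | 56.3 | 0.9 |
| 25.0 | 59.4 | 0.3 |
| 40.0 | 66.7 | 0.1 |
| 60.0 | 74.1 | 0.1 |
| 80.0 | 80.0 | 0 |

(readings scatter by 0.5 percentage points)

- the flask with the highest amount of target, in percent of the substrate charged ("all alike" if they lie within 1.5 percentage points) (violet / blue / green / all alike)
- final target, as a percentage of the substrate charged, in violet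
- final target, as a percentage of the substrate charged, in blue
- final target, as a percentage of the substrate charged, in green

- in a conversion other conformer counts as not yet reacted
- a reading or a percentage of target counts all its forms, free or not

1. Between 20.0 min and 80.0 min the winter L falls from 42.8% as a pseudo-first-order tail, so we read a tail constant 0.761 h⁻¹, the rate at which L shrinks.

2. Tail constant times time gives the tail number N, the count of time constants a flask is allowed. Once substrate has finished, L stands near s·exp(−N), where s is the share of lost substrate found in L at the first summer reading, 50.9%. N therefore gives no reading for blue.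

3. The last summer interval gives a cold constant of 0.0584 h⁻¹. Violet lies between the two temperatures, so we take their geometric mean, 0.211 h⁻¹, which gives N = 0.843 and target near 78.1%. Green is hotter than winter, so we reckon N of at least 3.04 and target near 97.6%.

4. The test: the winter readings span N = 0.761, less than green asks, so they cannot show whether L has a floor.

The forecast says green, with 75% in violet, 11.5% in blue and 99% in green, “essentially complete”. Its violet lies below our reckoning.

    substrate ⇌ other conformer (K = 2.90, k = 0.980 h⁻¹, Ea = 87.0 kJ mol⁻¹, ΔH = 12.0 kJ mol⁻¹)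
    substrate → target (k = 1.30 h⁻¹, Ea = 84.0 kJ mol⁻¹)
    other conformer → isomer of the product (k = 6.60 h⁻¹, Ea = 78.0 kJ mol⁻¹)
    target ⇌ isomer of the product (K = 0.680, k = 0.240 h⁻¹, Ea = 95.0 kJ mol⁻¹, ΔH = 25.0 kJ mol⁻¹)
    substrate + target → side product (k = 4.60 M⁻¹ h⁻¹, Ea = 49.0 kJ mol⁻¹)
    crystals ⇌ target, rate k6*(cs6 - [target]) while solid is left; crystals form when [target] > cs6 (solubility = 8.70 mM, k = 9.00 h⁻¹)
    (constants at 5 °C)

The flasks give 77.6% in violet, 11.6% in blue and 83.1% in green, so green leads. Green's target reads 82.4% at 2.00 h and 83.1% at 40.0 h, with isomer of the product at 14.4%; L is 16.9% at the asked time, against 2.42% from the tail number.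

For violet left until 6.0 h, our constant, applied as a plain exponential to the L of violet at the asked time, reckons L at 14.7% and target near 85.3%. The computed flask gives less target than that reckoning, 83.4%, so L there is 16.6%, made up of isomer of the product at 11.8% and side product at 4.87%.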